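The imidazole is disconnected at N1–C5. Ring carbon C5 and its methyl group are the two carbons of a terminal alkyne; C4, which carries the arylethyl chain, and N3 come from a propargylic amine; C2 with its four-carbon chain and N1 come from an amidine. In one operation the distal amidine NH adds 5-exo-dig to the internal alkyne carbon and the exocyclic methylene imidazoline aromatizes by hydrogen shift, so no carbonyl or halide is needed at C4 or C5. The precursor is a racemic N-propargylamidine with a free primary alcohol, built from a propargylic amine and a Pinner imidate. O-Acetylation of the resulting cypholophine finishes the route.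

Key step: step 7

Remark: the propargylic stereocentre is erased in the key step, so racemic tert-butanesulfinamide is used and all chiral intermediates are racemates.

Step 1
Reactants: 1 3-(3,4-dimethoxyphenyl)propan-1-ol
Product: 2 3-(3,4-dimethoxyphenyl)propanal
Conditions: TEMPO (10 mol %), PhI(OAc)2 (1.1 equiv), CH2Cl2, rt
Reagents that add atoms: none
Why: Oxoammonium-mediated alcohol oxidation (TEMPO/PhI(OAc)2) should stop at the aldehyde under anhydrous conditions and leave the electron-rich dimethoxyarene untouched.

Step 2
Reactants: 2 3-(3,4-dimethoxyphenyl)propanal; 3 tert-butanesulfinamide (racemic)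
Product: 4 (E)-N-[3-(3,4-dimethoxyphenyl)propylidene]-2-methylpropane-2-sulfinamide
Conditions: Ti(OEt)4 (2 equiv), THF, rt; brine work-up
Reagents that add atoms: none
Why: Ellman condensation, in which Ti(OEt)4 serves as Lewis acid and water scavenger, should give the E-configured N-sulfinyl aldimine without aldol self-condensation of the enolizable aldehyde.

Step 3
Reactants: 4 (E)-N-[3-(3,4-dimethoxyphenyl)propylidene]-2-methylpropane-2-sulfinamide; 5 ethynylmagnesium bromide
Product: 6 N-[5-(3,4-dimethoxyphenyl)pent-1-yn-3-yl]-2-methylpropane-2-sulfinamide (mixture of racemic diastereomers)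
Conditions: HC≡CMgBr (0.5 M in THF, 2.5 equiv), CH2Cl2, −78 °C to rt; sat. aq. NH4Cl
Reagents that add atoms: none
Why: 1,2-Addition of an alkynyl Grignard reagent to an activated N-sulfinyl aldimine (Ellman sulfinimine alkynylation) forms the propargylic C–C bond; the sulfinyl group biases the new carbon stereocentre, but its configuration is irrelevant because step 7 erases it.

Step 4
Reactants: 6 N-[5-(3,4-dimethoxyphenyl)pent-1-yn-3-yl]-2-methylpropane-2-sulfinamide
Product: 7 5-(3,4-dimethoxyphenyl)pent-1-yn-3-amine (racemic, free base)
Conditions: HCl (4 M in 1,4-dioxane, 2.5 equiv), MeOH, 0 °C to rt; then aq. NaOH, CH2Cl2 extraction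
Reagents that add atoms: none
Why: Acidic methanolysis of the N–S bond (standard sulfinamide cleavage) should free the primary amine, while the terminal alkyne and the aryl methyl ethers are inert to methanolic HCl at room temperature.

Step 5
Reactants: 8 5-hydroxypentanenitrile
Product: 9 methyl 5-hydroxypentanimidate hydrochloride
Conditions: HCl (4 M in 1,4-dioxane, excess), MeOH (5 equiv), 0 °C; evaporation below 25 °C, Et2O trituration, used at once
Reagents that add atoms: methanol, CO; hydrogen chloride, Cl
Why: Pinner reaction, in which the HCl-activated nitrile is trapped by methanol held in excess at 0 °C so that intermolecular addition outruns capture by the remote hydroxyl, and the salt is used crude to avoid thermal breakdown.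

Step 6
Reactants: 7 5-(3,4-dimethoxyphenyl)pent-1-yn-3-amine; 9 methyl 5-hydroxypentanimidate hydrochloride
Product: 10 N-[5-(3,4-dimethoxyphenyl)pent-1-yn-3-yl]-5-hydroxypentanimidamide (racemic, free base)
Conditions: 9 (1.2 equiv), MeOH, 0 °C to rt; then cold 2 M aq. NaOH, CH2Cl2/i-PrOH extraction, used without storage
Reagents that add atoms: none
Why: Aminolysis of an imidate salt (Pinner amidine synthesis): the primary amine adds to the protonated imidate and methanol is expelled to give the N-monosubstituted amidine, with alkyne and hydroxyl as spectators.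

Step 7
Reactants: 10 N-[5-(3,4-dimethoxyphenyl)pent-1-yn-3-yl]-5-hydroxypentanimidamide
Product: 12 cypholophine [4-{4-[2-(3,4-dimethoxyphenyl)ethyl]-5-methyl-1H-imidazol-2-yl}butan-1-ol], via 5-methylidene-imidazoline 11 (not isolated)
Conditions: Cs2CO3 (0.5 equiv), DMSO, 80 °C
Reagents that add atoms: none
Why: Carbonate in DMSO reversibly deprotonates the amidine, the distal nitrogen adds to the internal alkyne carbon, and protonation of the vinyl anion gives the exocyclic methylene imidazoline 11, which the same base converts into the aromatic imidazole by a 1,3-prototropic shift of the C4 hydrogen to the methylene carbon. The closest known reaction type is the base-promoted cycloisomerization of N-propargylamidines and N-propargylguanidines to 4(5)-methylimidazoles and 2-aminoimidazoles. The imidazole ring is closed in the 5-exo-dig mode, forming the N1–C5 bond. No stereocentre is created, and the only one present, the propargylic carbon, becomes sp2 on aromatization, which is why racemic material suffices. The required regioselectivity (5-exo-dig over 6-endo-dig) is secured by the terminal alkyne, since attack at the internal carbon puts the developing negative charge on the unsubstituted terminus and forms an unstrained five-membered cyclic amidine, whereas the proximal nitrogen could only close a three-membered ring and the hydroxyl group a nine-membered one. Aromatization should make the sequence irreversible.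

Step 8
Reactants: 12 cypholophine
Product: 13 O-acetylcypholophine, 4-{4-[2-(3,4-dimethoxyphenyl)ethyl]-5-methyl-1H-imidazol-2-yl}butyl acetate
Conditions: Ac2O (1.5 equiv), pyridine, 0 °C to rt; MeOH quench, aq. NaHCO3 work-up
Reagents that add atoms: acetic anhydride, CC(=O)OC(C)=O
Why: Pyridine-mediated O-acetylation of the unhindered primary alcohol should be selective; the ring NH, flanked by two alkyl groups, is not expected to keep an acetyl group, because an N-acylimidazole is an acyl donor that the methanol quench would cleave.

Compound list
1 | 3-(3,4-dimethoxyphenyl)propan-1-ol | COc1ccc(CCCO)cc1OC | starting material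
2 | 3-(3,4-dimethoxyphenyl)propanal | COc1ccc(CCC=O)cc1OC | intermediate
3 | tert-butanesulfinamide (2-methylpropane-2-sulfinamide, racemic) | CC(C)(C)S(N)=O | starting material
4 | (E)-N-[3-(3,4-dimethoxyphenyl)propylidene]-2-methylpropane-2-sulfinamide (racemic at sulfur) | COc1ccc(CC/C=N/S(=O)C(C)(C)C)cc1OC | intermediate
5 | ethynylmagnesium bromide | C#C[Mg]Br | starting material
6 | N-[5-(3,4-dimethoxyphenyl)pent-1-yn-3-yl]-2-methylpropane-2-sulfinamide (mixture of racemic diastereomers) | COc1ccc(CCC(NS(=O)C(C)(C)C)C#C)cc1OC | intermediate
7 | 5-(3,4-dimethoxyphenyl)pent-1-yn-3-amine (racemic, free base) | COc1ccc(CCC(N)C#C)cc1OC | intermediate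
8 | 5-hydroxypentanenitrile | N#CCCCCO | starting material
9 | methyl 5-hydroxypentanimidate hydrochloride | COC(=N)CCCCO.Cl | intermediate
10 | N-[5-(3,4-dimethoxyphenyl)pent-1-yn-3-yl]-5-hydroxypentanimidamide (racemic, free base) | COc1ccc(CCC(NC(=N)CCCCO)C#C)cc1OC | intermediate
11 | 4-{4-[2-(3,4-dimethoxyphenyl)ethyl]-5-methylidene-4,5-dihydro-1H-imidazol-2-yl}butan-1-ol (racemic, not isolated) | COc1ccc(CCC2N=C(CCCCO)NC2=C)cc1OC | intermediate
12 | cypholophine, 4-{4-[2-(3,4-dimethoxyphenyl)ethyl]-5-methyl-1H-imidazol-2-yl}butan-1-ol | COc1ccc(CCc2nc(CCCCO)[nH]c2C)cc1OC | intermediate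
13 | O-acetylcypholophine, 4-{4-[2-(3,4-dimethoxyphenyl)ethyl]-5-methyl-1H-imidazol-2-yl}butyl acetate | COc1ccc(CCc2nc(CCCCOC(C)=O)[nH]c2C)cc1OC | target

Total step count: 8. Longest linear sequence: 7 steps (steps 1–4 and 6–8, from 1 to 13); step 5 is a one-step side branch.

Steps most likely to fail

Step 7. The weakly acidic alkyl amidine may close slowly, and at 80 °C the hydroxyl may attack the amidine carbon with loss of ammonia; closure in the 6-endo mode is a further possibility. The fallback replaces alkyne hydroamination by carbonyl condensation; it sets out from 7 and comes back at 12. Amine 7, converted in the flask to its hydrochloride with one equivalent of HCl, is subjected to Markovnikov hydration of the terminal alkyne (NaAuCl4 cat., aq. MeOH, reflux) to give 3-amino-5-(3,4-dimethoxyphenyl)pentan-2-one hydrochloride F1. Condensation of this α-aminoketone salt with imidate salt 9 (KOAc, MeOH, reflux) is the classical α-aminoketone/imidate imidazole synthesis and should deliver 12 by amidine formation and cyclodehydration.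

Step 5. The δ-hydroxyl may capture the activated nitrile or the imidate intramolecularly, leading through cyclic imidate and ortho ester stages to lactone-type material and ammonium chloride, and the salt may lose methyl chloride on warming. The fallback carries the oxygen as a benzyl ether; it sets out from 8 and comes back at 12. O-Benzylation (NaH, BnBr, THF) should give 5-(benzyloxy)pentanenitrile F2, and a Pinner reaction as in step 5 gives methyl 5-(benzyloxy)pentanimidate hydrochloride F3. Aminolysis with 7 as in step 6 gives N-[5-(3,4-dimethoxyphenyl)pent-1-yn-3-yl]-5-(benzyloxy)pentanimidamide F4. Cycloisomerization under the conditions of step 7 passes through 2-[4-(benzyloxy)butyl]-4-[2-(3,4-dimethoxyphenyl)ethyl]-5-methylidene-4,5-dihydro-1H-imidazole F5 (not isolated) to 2-[4-(benzyloxy)butyl]-4-[2-(3,4-dimethoxyphenyl)ethyl]-5-methyl-1H-imidazole F6. Hydrogenolysis (H2, Pd(OH)2/C, EtOH, AcOH) then returns to 12. This fallback also removes the hydroxyl from the amidination and from the ring closure.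

Step 3. The basic acetylide may deprotonate the enolizable sulfinyl aldimine at the α-carbon and so stall the addition. The fallback introduces nitrogen by substitution; it sets out from 2 and comes back at 7. Addition of 5 to aldehyde 2 (THF, −78 °C to 0 °C; sat. aq. NH4Cl) should give 5-(3,4-dimethoxyphenyl)pent-1-yn-3-ol F7. Mitsunobu reaction with phthalimide (PPh3, DIAD, THF, 0 °C to rt) gives 2-[5-(3,4-dimethoxyphenyl)pent-1-yn-3-yl]isoindoline-1,3-dione F8, and hydrazinolysis (N2H4·H2O, EtOH, reflux) frees amine 7.

Further compounds
F1 | step 7 | 3-amino-5-(3,4-dimethoxyphenyl)pentan-2-one hydrochloride (racemic) | COc1ccc(CCC(N)C(C)=O)cc1OC.Cl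
F2 | step 5 | 5-(benzyloxy)pentanenitrile | N#CCCCCOCc1ccccc1
F3 | step 5 | methyl 5-(benzyloxy)pentanimidate hydrochloride | COC(=N)CCCCOCc1ccccc1.Cl
F4 | step 5 | N-[5-(3,4-dimethoxyphenyl)pent-1-yn-3-yl]-5-(benzyloxy)pentanimidamide (racemic) | COc1ccc(CCC(NC(=N)CCCCOCc2ccccc2)C#C)cc1OC
F5 | step 5 | 2-[4-(benzyloxy)butyl]-4-[2-(3,4-dimethoxyphenyl)ethyl]-5-methylidene-4,5-dihydro-1H-imidazole (racemic, not isolated) | COc1ccc(CCC2N=C(CCCCOCc3ccccc3)NC2=C)cc1OC
F6 | step 5 | 2-[4-(benzyloxy)butyl]-4-[2-(3,4-dimethoxyphenyl)ethyl]-5-methyl-1H-imidazole | COc1ccc(CCc2nc(CCCCOCc3ccccc3)[nH]c2C)cc1OC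
F7 | step 3 | 5-(3,4-dimethoxyphenyl)pent-1-yn-3-ol (racemic) | COc1ccc(CCC(O)C#C)cc1OC
F8 | step 3 | 2-[5-(3,4-dimethoxyphenyl)pent-1-yn-3-yl]isoindoline-1,3-dione (racemic) | COc1ccc(CCC(C#C)N2C(=O)c3ccccc3C2=O)cc1OC
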